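**Retrosynthetic overview**

1. Numbering (drimane): ring A = C1–C5 + C10 (C3 carries the ester oxygen, C4 the gem-dimethyl, C10 the angular methyl). Ring B = C5–C10 (C6 ketone, C7=C8, C12 = methyl on C8, C11 = OCH2 carbon on C9).
2. Last disconnection: C9–C11, by γ-alkylation of the ring B silyl dienol ether with the chloromethyl ether of isofraxidin; this joins the coumarin and sets C9 anti to the C10 methyl.
3. Key disconnection: ring B is opened at C5–C6 and C9–C10 in a [4+2] sense. C6–C7–C8(C12)–C9 becomes the dienolate of a 3-methylbut-3-enoate, and ring A becomes the alkene C5=C10 of (R)-2,2,4-trimethylcyclohex-3-en-1-ol.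
4. Enabling feature: the C3 oxygen of ring A is 1,3 to C5 and on the face opposite the C10 methyl, and C6 is a carbonyl carbon. C6 can therefore be the acyl carbon of the C3 ester, whose silyl ketene acetal (diene C6=C7–C8=C9) reaches C5=C10 from that face through a temporary C3–O–C6 bridge that hydrolysis removes.
5. Ring order: coumarin bought intact; ring A from a cyclohexenone (C3 by CBS reduction); ring B plus the temporary oxolane in the key step; bridge opened and C5 epimerised to the trans fusion; coumarin joined last.

Key step: step 5

Remark: isofraxidin (13) and 4-methylcyclohex-2-en-1-one (1) are taken as commercially available; α/β descriptors refer to the usual drimane drawing with the C10 methyl β.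

**Step 1**
Reactants: 1 4-methylcyclohex-2-en-1-one (racemic)
Product: 2 2,2,4-trimethylcyclohex-3-en-1-one
Conditions: KOtBu (2.2 equiv), tBuOH, rt; MeI (2.3 equiv)
Reagents that add atoms: iodomethane, CI
Why: Deconjugative α,α-dialkylation of an enone: the extended dienolate is methylated twice at the α-carbon, which moves the alkene to C5=C10 and erases the stereocentre of 1; no new stereocentre.

**Step 2**
Reactants: 2 2,2,4-trimethylcyclohex-3-en-1-one
Product: 3 (1R)-2,2,4-trimethylcyclohex-3-en-1-ol
Conditions: (S)-2-methyl-CBS-oxazaborolidine (10 mol %), BH3·SMe2, THF, −20 °C; MeOH quench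
Reagents that add atoms: none
Why: Corey–Bakshi–Shibata reduction; the quaternary CMe2 flank is the large group and the CH2 flank the small one, so the (S)-catalyst should deliver hydride to give the (R)-carbinol that becomes C3.

**Step 3**
Reactants: 3 (1R)-2,2,4-trimethylcyclohex-3-en-1-ol; 4 3-methylbut-3-enoic acid
Product: 5 (1R)-2,2,4-trimethylcyclohex-3-en-1-yl 3-methylbut-3-enoate
Conditions: DCC, DMAP (5 mol %), CH2Cl2, 0 °C
Reagents that add atoms: none
Why: Steglich esterification, run cold with little DMAP so that the β,γ-alkene of the acid is not drawn into conjugation; C3 is untouched.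

**Step 4**
Reactants: 5 (1R)-2,2,4-trimethylcyclohex-3-en-1-yl 3-methylbut-3-enoate
Product: 6 tert-butyl{[(1E)-3-methyl-1-{[(1R)-2,2,4-trimethylcyclohex-3-en-1-yl]oxy}buta-1,3-dien-1-yl]oxy}dimethylsilane (vinylketene silyl acetal, ring A oxygen cis to C8)
Conditions: LiN(iPr)2 (LDA, commercial solution, 1.1 equiv), THF, −78 °C; TBSCl, THF/DMPU, −78 °C to rt; pentane, filtration, no aqueous work-up
Reagents that add atoms: tert-butyl(chloro)dimethylsilane, CC(C)(C)[Si](C)(C)Cl
Why: Ireland-type ester enolisation and O-silylation; α-deprotonation of the β,γ-unsaturated ester gives the C6=C7–C8=C9 dienolate regiospecifically, and enolisation in THF without cosolvent should place the ring A oxygen cis to C8 as the tether needs.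

**Step 5**
Reactants: 6 vinylketene silyl acetal
Product: 8 cis-fused 3α-hydroxy-11-nordrim-7-en-6-one (H5 cis to the C10 methyl), via bridged silyl ketal cycloadduct 7 (not isolated)
Conditions: PhMe (0.01 M), BHT (cat.), sealed tube, 170 °C; then HF·pyridine, THF, 0 °C
Reagents that add atoms: none
Why: Proposed new method: on heating, the 1-alkoxy-1-silyloxy diene C6=C7–C8=C9 of 6 should add across the unactivated ring A alkene C5=C10 in a concerted, asynchronous intramolecular [4+2] cycloaddition (C6–C5 leading, C9–C10 following) to give silyl ketal 7, and fluoride then removes the silyl group so that the ketal collapses to the C6 ketone (already conjugated with C7=C8) and releases the C3 hydroxyl. The closest known reaction types are type 1 intramolecular Diels–Alder reactions of 1-silyloxy dienes with unactivated alkenes through three-atom tethers and the intermolecular Diels–Alder reactions of ester-derived vinylketene silyl acetals; new is that the ester oxygen itself is the tether and the dienophile is a trisubstituted ring alkene. Ring B closes by the cycloaddition itself, and the temporary oxolane C3–O–C6–C5–C4 closes as the tether ring (5-exo at C5), giving a 6-oxabicyclo[3.2.1]octane that needs the C3–O bond pseudo-axial, which the C4 gem-dimethyl group does not penalise. The only controlling element is the C3 stereocentre: its oxygen can deliver C6 only to the face of C5=C10 on which it stands, so C9–C10 forms on that same face, the C10 methyl is pushed to the opposite face (correct C10) and H5 ends cis to that methyl (cis fusion, corrected in step 6), while C6 stops being a stereocentre on hydrolysis. The step needs site selectivity for C6→C5/C9→C10 over C6→C10/C9→C5, secured by the short tether (five-membered bridge against a boat-locked bicyclo[2.2.2] alternative) and by the unsubstituted C9 terminus building the quaternary C10, and it needs the diene to survive the temperature, for which the TBS acetal, the absence of a 1,5-hydrogen-shift pathway and high dilution are chosen.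

**Step 6**
Reactants: 8 cis-fused 3α-hydroxy-11-nordrim-7-en-6-one
Product: 9 trans-fused 3α-hydroxy-11-nordrim-7-en-6-one (H5 anti to the C10 methyl)
Conditions: NaOMe (0.2 equiv), MeOH, rt
Reagents that add atoms: none
Why: Base-mediated epimerisation at C5 (α to the C6 ketone) through the cross-conjugated enolate; equilibration should favour the trans-fused decalone, as in related 6-oxo decalins, and leaves C3 and C10 unchanged.

**Step 7**
Reactants: 9 trans-fused 3α-hydroxy-11-nordrim-7-en-6-one; 10 3-methylbutanoic anhydride
Product: 11 3α-(3-methylbutanoyloxy)-11-nordrim-7-en-6-one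
Conditions: DMAP (cat.), pyridine, 60 °C
Reagents that add atoms: none
Why: DMAP-catalysed acylation of the hindered axial C3 alcohol, with retention at C3.

**Step 8**
Reactants: 11 3α-(3-methylbutanoyloxy)-11-nordrim-7-en-6-one
Product: 12 6-(tert-butyldimethylsilyloxy)-11-nordrima-6,8-dien-3α-yl 3-methylbutanoate (linear silyl dienol ether)
Conditions: TBSOTf (1.3 equiv), Et3N, CH2Cl2, 0 °C to rt (equilibrating)
Reagents that add atoms: tert-butyldimethylsilyl trifluoromethanesulfonate, CC(C)(C)[Si](C)(C)OS(=O)(=O)C(F)(F)F
Why: Soft enolisation (silyl triflate and amine) under equilibrating conditions should give the thermodynamic endocyclic dienol ether C6(OSi)=C7–C8=C9 by γ-deprotonation at the ring CH2 C9, since the α′ position C5 is a hindered tertiary CH; no stereocentre is formed.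

**Step 9**
Reactants: 13 isofraxidin (7-hydroxy-6,8-dimethoxy-2H-chromen-2-one)
Product: 14 6,8-dimethoxy-7-[(methylsulfanyl)methoxy]-2H-chromen-2-one
Conditions: NaH, DMF, 0 °C; ClCH2SMe, NaI (cat.), rt
Reagents that add atoms: chloromethyl methyl sulfide, CSCCl
Why: Williamson ether synthesis; the phenoxide displaces chloride to give the O,S-acetal.

**Step 10**
Reactants: 14 6,8-dimethoxy-7-[(methylsulfanyl)methoxy]-2H-chromen-2-one
Product: 15 7-(chloromethoxy)-6,8-dimethoxy-2H-chromen-2-one
Conditions: SO2Cl2 (1.05 equiv), CH2Cl2, −20 to 0 °C; volatiles removed, used crude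
Reagents that add atoms: sulfuryl chloride, O=S(=O)(Cl)Cl
Why: Chlorinolysis of the O,S-acetal (S-chlorination, then fragmentation to the aryloxymethyl chloride and MeSCl); the sulfide should react well before the arene at low temperature.

**Step 11**
Reactants: 12 linear silyl dienol ether; 15 7-(chloromethoxy)-6,8-dimethoxy-2H-chromen-2-one
Product: 16 CNP0279705.1 (target)
Conditions: ZnBr2 (20 mol %), CH2Cl2, −40 to 0 °C
Reagents that add atoms: none
Why: Lewis-acid-mediated vinylogous Mukaiyama-type alkylation; the aryloxymethyl cation should attack the γ-carbon C9 on the face anti to the axial C10 methyl, placing C11 trans to that methyl, and loss of the silyl group to chloride restores the C7=C8 enone.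

**Compound list**

1 | 4-methylcyclohex-2-en-1-one (racemic) | CC1CCC(=O)C=C1 | starting material
2 | 2,2,4-trimethylcyclohex-3-en-1-one | CC1=CC(C)(C)C(=O)CC1 | intermediate
3 | (1R)-2,2,4-trimethylcyclohex-3-en-1-ol | CC1=CC(C)(C)[C@H](O)CC1 | intermediate
4 | 3-methylbut-3-enoic acid | CC(=C)CC(=O)O | starting material
5 | (1R)-2,2,4-trimethylcyclohex-3-en-1-yl 3-methylbut-3-enoate | CC1=CC(C)(C)[C@H](OC(=O)CC(C)=C)CC1 | intermediate
6 | tert-butyl{[(1E)-3-methyl-1-{[(1R)-2,2,4-trimethylcyclohex-3-en-1-yl]oxy}buta-1,3-dien-1-yl]oxy}dimethylsilane | CC1=CC(C)(C)[C@H](O/C(O[Si](C)(C)C(C)(C)C)=C\C(C)=C)CC1 | intermediate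
7 | bridged silyl ketal cycloadduct: 3α,6-epoxy-6-(tert-butyldimethylsilyloxy)-11-nordrim-7-ene, cis-fused, C3–O, C5–C6 and C9–C10 on one face of ring A | C[C@@]12CC[C@H]3O[C@@](O[Si](C)(C)C(C)(C)C)(C=C(C)C1)[C@@H]2C3(C)C | intermediate (not isolated)
8 | cis-fused 3α-hydroxy-11-nordrim-7-en-6-one (H5 cis to the C10 methyl) | CC1=CC(=O)[C@@H]2C(C)(C)[C@H](O)CC[C@]2(C)C1 | intermediate
9 | trans-fused 3α-hydroxy-11-nordrim-7-en-6-one (H5 anti to the C10 methyl) | CC1=CC(=O)[C@H]2C(C)(C)[C@H](O)CC[C@]2(C)C1 | intermediate
10 | 3-methylbutanoic anhydride | CC(C)CC(=O)OC(=O)CC(C)C | starting material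
11 | 3α-(3-methylbutanoyloxy)-11-nordrim-7-en-6-one | CC1=CC(=O)[C@H]2C(C)(C)[C@H](OC(=O)CC(C)C)CC[C@]2(C)C1 | intermediate
12 | 6-(tert-butyldimethylsilyloxy)-11-nordrima-6,8-dien-3α-yl 3-methylbutanoate | CC1=C[C@@]2(C)CC[C@@H](OC(=O)CC(C)C)C(C)(C)[C@@H]2C(O[Si](C)(C)C(C)(C)C)=C1 | intermediate
13 | isofraxidin (7-hydroxy-6,8-dimethoxy-2H-chromen-2-one) | COc1cc2ccc(=O)oc2c(OC)c1O | starting material
14 | 6,8-dimethoxy-7-[(methylsulfanyl)methoxy]-2H-chromen-2-one | COc1cc2ccc(=O)oc2c(OC)c1OCSC | intermediate
15 | 7-(chloromethoxy)-6,8-dimethoxy-2H-chromen-2-one | COc1cc2ccc(=O)oc2c(OC)c1OCCl | intermediate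
16 | CNP0279705.1: 6,8-dimethoxy-7-{[3α-(3-methylbutanoyloxy)-6-oxodrim-7-en-11-yl]oxy}coumarin, H5 and C11 on the face opposite the C10 methyl | COc1cc2ccc(=O)oc2c(OC)c1OC[C@@H]1C(C)=CC(=O)[C@H]2C(C)(C)[C@H](OC(=O)CC(C)C)CC[C@]12C | target

**Totals**

Total step count: 11. Longest linear sequence: 9 steps (steps 1–8 and 11); steps 9–10 form the short coumarin branch.

**Steps most likely to fail**

Step 5. The unactivated, hindered ring A alkene may react too slowly, so that thermal O-to-C silyl migration or decomposition of the ketene acetal outruns the cycloaddition. The fallback makes the same two bonds by a silicon-tethered intramolecular Diels–Alder reaction, a known reaction type with a longer, more flexible tether and a less hindered, thermally robust (E)-1-silyloxy diene. It sets out from alcohol 3, which would be treated with iPr2Si(OTf)2 and Et3N and then with 3-methylbut-2-enal and more Et3N to give the mixed silaketal dienyl ether F1. Heating in toluene (180–200 °C, sealed tube) would give the dioxasilepane-bridged cycloadduct F2, again on the face of the C3 oxygen; both C6 epimers serve. TBAF would cleave the tether to the cis-fused 3α,6-diol F3, and MnO2 would oxidise only the allylic C6 alcohol, which returns to the route at 8.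

Step 11. Attack may occur at C7 instead of C9 or with poor facial selectivity, or the chloromethyl ether 15 may be consumed by Friedel–Crafts self-alkylation. The fallback separates the two bond formations. It sets out from dienol ether 12, which would be hydroxymethylated at C9 with aqueous formaldehyde and Yb(OTf)3 (THF/H2O) to give the 11-hydroxy enone F4. A Mitsunobu etherification (PPh3, DIAD, THF) with isofraxidin 13 would then form the C11–O bond, and the fallback comes back at 16.

Step 8. Enolisation may run toward the C12 methyl (exocyclic diene) or toward C5 instead of C9. The fallback fixes the position of the diene through a halide. It sets out from enone 11, which would undergo radical γ-bromination (NBS, AIBN cat., PhCF3, 80 °C) at the ring position C9 to give the 9-bromo enone F5. Zn dust and TBSCl in THF/DMPU would then give the dienol ether by reductive O-silylation, with the new double bond necessarily at C8=C9, and the fallback comes back at 12.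

**Further compounds**

F1 | step 5 | {[(1E)-3-methylbuta-1,3-dien-1-yl]oxy}di(propan-2-yl){[(1R)-2,2,4-trimethylcyclohex-3-en-1-yl]oxy}silane | CC1=CC(C)(C)[C@H](O[Si](C(C)C)(C(C)C)O/C=C/C(C)=C)CC1
F2 | step 5 | 3α,6-O,O-[di(propan-2-yl)silanediyl]-bridged cis-fused 11-nordrim-7-ene-3,6-diol (C6 epimers) | CC1=CC2O[Si](C(C)C)(C(C)C)O[C@@H]3CC[C@](C)(C1)[C@H]2C3(C)C
F3 | step 5 | cis-fused 11-nordrim-7-ene-3α,6-diol (C6 epimers) | CC1=CC(O)[C@@H]2C(C)(C)[C@H](O)CC[C@]2(C)C1
F4 | step 11 | 11-hydroxy-3α-(3-methylbutanoyloxy)drim-7-en-6-one (C11 anti to the C10 methyl) | OC[C@@H]1C(C)=CC(=O)[C@H]2C(C)(C)[C@H](OC(=O)CC(C)C)CC[C@]12C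
F5 | step 8 | 9-bromo-3α-(3-methylbutanoyloxy)-11-nordrim-7-en-6-one (C9 epimers) | CC1=CC(=O)[C@H]2C(C)(C)[C@H](OC(=O)CC(C)C)CC[C@]2(C)C1Br
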